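**Retrosynthetic overview**
Fischerin ⇒ (fluoride desilylation, carbinol oxidation) ⇒ a one-flask union of three pieces on a 3-bromo-5-iodo-2-pyridone: first the pyridone C5–cyclohexane C1′ bond (intramolecular), then the pyridone C3–CH(OH)–decalin bond.
Enabling feature: the oxygen on pyridone C4 (ortho to C5) and the secondary oxygen on cyclohexane C4′ lie on the same side as the C5–C1′ bond (pyridone cis to C4′–OH and to the oxirane, C1′–OH trans). A di-tert-butylsilylene between these two oxygens makes the ketone addition intramolecular through a temporary nine-membered ring and delivers C5 to the carbonyl face syn to the oxirane, the face an untethered nucleophile is expected to avoid.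
Pieces: epoxy ketone 6 (cyclohexa-1,3-diene, enzymatic desymmetrisation, hydroxyl-directed epoxidation); N-alkoxy pyridone 13 (from 2-chloro-4-nitropyridine N-oxide); cis-decalin aldehyde 26 (Z-triene intramolecular Diels–Alder, C1 epimerisation, auxiliary resolution).
Ring order: oxirane on the bought carbocycle; pyridine ring bought; both decalin rings at once by cycloaddition; temporary silacycle closed in the key step and opened by fluoride in the last step.

Key step: step 21

Assumption: the hydrolase of step 2 is chosen to cleave the acetate on the carbon that becomes the (S)-carbinol (3 as drawn); if the available enzyme has the opposite sense, 3 follows from lipase mono-acetylation of the meso-diol. Racemic compounds 20–23 are drawn as the enantiomer that is carried on.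

**Route**

Step 1
Reactants: 1 cyclohexa-1,3-diene
Product: 2 cis-cyclohex-2-ene-1,4-diyl diacetate (meso)
Conditions: Pd(OAc)2 (5 mol %), LiCl (cat.), LiOAc, p-benzoquinone, AcOH, 25 °C
Reagents that add atoms: acetic acid CC(=O)O
Why: Pd(II)-catalysed 1,4-diacetoxylation of a cyclic 1,3-diene; with catalytic chloride the second acetate attacks the π-allyl intermediate externally, so both acetates end cis.

Step 2
Reactants: 2 cis-cyclohex-2-ene-1,4-diyl diacetate
Product: 3 (1R,4S)-4-hydroxycyclohex-2-en-1-yl acetate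
Conditions: electric-eel acetylcholinesterase (or a screened lipase), pH 7 phosphate buffer, 25 °C
Reagents that add atoms: none
Why: enzymatic desymmetrisation of a meso-diacetate, in which hydrolysis of one enantiotopic ester sets both stereocentres.

Step 3
Reactants: 3 (1R,4S)-4-hydroxycyclohex-2-en-1-yl acetate
Product: 4 (1R,2R,5S,6S)-5-hydroxy-7-oxabicyclo[4.1.0]heptan-2-yl acetate (oxirane cis to OH and OAc)
Conditions: mCPBA, CH2Cl2, 0 °C
Reagents that add atoms: mCPBA O=C(OO)c1cccc(Cl)c1
Why: hydroxyl-directed (Henbest) peracid epoxidation; the allylic OH hydrogen-bonds the peracid, so the oxirane forms on the face that carries OH and OAc.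

Step 4
Reactants: 4 (1R,2R,5S,6S)-5-hydroxy-7-oxabicyclo[4.1.0]heptan-2-yl acetate
Product: 5 (1R,2R,6R)-5-oxo-7-oxabicyclo[4.1.0]heptan-2-yl acetate
Conditions: Dess–Martin periodinane, pyridine, CH2Cl2, 0 °C to rt
Reagents that add atoms: none
Why: Dess–Martin oxidation of a secondary alcohol under buffered, non-basic conditions that leave oxirane and acetate untouched.

Step 5
Reactants: 5 (1R,2R,6R)-5-oxo-7-oxabicyclo[4.1.0]heptan-2-yl acetate
Product: 6 (1R,5R,6R)-5-hydroxy-7-oxabicyclo[4.1.0]heptan-2-one (oxirane cis to OH)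
Conditions: immobilised Candida antarctica lipase B, pH 7 phosphate buffer/MTBE, 30 °C
Reagents that add atoms: none
Why: lipase-catalysed hydrolysis of a secondary acetate at neutral pH, chosen because an α,β-epoxy ketone should not be exposed to alkoxide.

Step 6
Reactants: 7 2-chloro-4-nitropyridine 1-oxide
Product: 8 4-(benzyloxy)-2-chloropyridine 1-oxide
Conditions: BnOH, NaH, THF, 0 °C
Reagents that add atoms: benzyl alcohol OCc1ccccc1
Why: nucleophilic aromatic substitution, in which the 4-nitro group of a pyridine N-oxide is displaced by alkoxide faster than the 2-chloride.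

Step 7
Reactants: 8 4-(benzyloxy)-2-chloropyridine 1-oxide
Product: 9 4-(benzyloxy)-1-hydroxypyridin-2(1H)-one
Conditions: KOH (10 % aq.), 80 °C; then HCl
Reagents that add atoms: potassium hydroxide [K+].[OH-]
Why: SNAr hydrolysis of a 2-chloropyridine N-oxide, whose product exists as the 1-hydroxy-2-pyridone tautomer.

Step 8
Reactants: 9 4-(benzyloxy)-1-hydroxypyridin-2(1H)-one
Product: 10 4-(benzyloxy)-1-[2-(trimethylsilyl)ethoxy]pyridin-2(1H)-one
Conditions: Me3SiCH2CH2OH, PPh3, DIAD, THF, 0 °C to rt
Reagents that add atoms: 2-(trimethylsilyl)ethanol OCC[Si](C)(C)C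
Why: Mitsunobu O-alkylation of the acidic hydroxamic N–OH, which puts a fluoride-labile group on the N–O oxygen.

Step 9
Reactants: 10 4-(benzyloxy)-1-[2-(trimethylsilyl)ethoxy]pyridin-2(1H)-one
Product: 11 4-hydroxy-1-[2-(trimethylsilyl)ethoxy]pyridin-2(1H)-one
Conditions: H2 (1 atm), 10 % Pd/C, EtOAc, rt
Reagents that add atoms: none
Why: hydrogenolysis of the benzyl ether under conditions mild enough to keep the N–O–alkyl bond.

Step 10
Reactants: 11 4-hydroxy-1-[2-(trimethylsilyl)ethoxy]pyridin-2(1H)-one
Product: 12 3-bromo-4-hydroxy-1-[2-(trimethylsilyl)ethoxy]pyridin-2(1H)-one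
Conditions: NBS (1.0 equiv), MeCN, 0 °C
Reagents that add atoms: N-bromosuccinimide O=C1CCC(=O)N1Br
Why: electrophilic bromination at C3, the carbon between the two oxygen-bearing carbons and the most nucleophilic site of a 4-hydroxy-2-pyridone.

Step 11
Reactants: 12 3-bromo-4-hydroxy-1-[2-(trimethylsilyl)ethoxy]pyridin-2(1H)-one
Product: 13 3-bromo-4-hydroxy-5-iodo-1-[2-(trimethylsilyl)ethoxy]pyridin-2(1H)-one
Conditions: NIS (1.05 equiv), MeCN, rt
Reagents that add atoms: N-iodosuccinimide O=C1CCC(=O)N1I
Why: electrophilic iodination at C5, the only remaining position activated by the 4-OH and the ring nitrogen.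

Step 12
Reactants: 14 2-(3-chloropropyl)-1,3-dioxolane; 15 (2E,4E)-hexa-2,4-dien-1-yl acetate
Product: 17 2-[(5E,7E)-nona-5,7-dien-1-yl]-1,3-dioxolane, via Grignard reagent 16 (not isolated)
Conditions: Mg, THF, 50 °C; then 15, Li2CuCl4 (2 mol %), THF, −20 °C
Reagents that add atoms: none
Why: copper-catalysed coupling of a Grignard reagent with a dienylic acetate at the α-carbon, which keeps the conjugated (E,E)-diene.

Step 13
Reactants: 17 2-[(5E,7E)-nona-5,7-dien-1-yl]-1,3-dioxolane
Product: 18 (6E,8E)-deca-6,8-dienal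
Conditions: AcOH/H2O/THF, 45 °C
Reagents that add atoms: water O
Why: mild acid-catalysed acetal hydrolysis that should not isomerise the diene.

Step 14
Reactants: 18 (6E,8E)-deca-6,8-dienal
Product: 19 methyl (2Z,8E,10E)-dodeca-2,8,10-trienoate
Conditions: (CF3CH2O)2P(O)CH2CO2Me, KHMDS, 18-crown-6, THF, −78 °C
Reagents that add atoms: methyl bis(2,2,2-trifluoroethyl)phosphonoacetate COC(=O)CP(=O)(OCC(F)(F)F)OCC(F)(F)F
Why: Still–Gennari olefination, which gives the (Z)-enoate under kinetic control.

Step 15
Reactants: 19 methyl (2Z,8E,10E)-dodeca-2,8,10-trienoate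
Product: 20 rac-methyl (1S,2S,4aR,8aR)-2-methyl-1,2,4a,5,6,7,8,8a-octahydronaphthalene-1-carboxylate (all-cis)
Conditions: toluene, BHT (cat.), 170 °C, sealed tube
Reagents that add atoms: none
Why: intramolecular Diels–Alder reaction; the (Z)-dienophile with the ester endo puts ester, tether and the diene methyl on one face, which should give mainly the cis-fused adduct, and the trans-fused isomer is removed by chromatography.

Step 16
Reactants: 20 rac-methyl (1S,2S,4aR,8aR)-2-methyl-1,2,4a,5,6,7,8,8a-octahydronaphthalene-1-carboxylate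
Product: 22 rac-(1R,2S,4aR,8aR)-2-methyl-1,2,4a,5,6,7,8,8a-octahydronaphthalene-1-carboxylic acid, via epimerised methyl ester 21 (not isolated)
Conditions: NaOMe, MeOH, 65 °C; then NaOH, H2O, 65 °C; HCl
Reagents that add atoms: sodium hydroxide [Na+].[OH-]
Why: epimerisation at C1 through the ester enolate to the more stable epimer (carboxyl trans to the C2 methyl and to C8), followed by saponification.

Step 17
Reactants: 22 rac-(1R,2S,4aR,8aR)-2-methyl-1,2,4a,5,6,7,8,8a-octahydronaphthalene-1-carboxylic acid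
Product: 24 (4S)-4-benzyl-3-[(1R,2S,4aR,8aR)-2-methyl-1,2,4a,5,6,7,8,8a-octahydronaphthalene-1-carbonyl]-1,3-oxazolidin-2-one, via mixed pivalic anhydride 23 (not isolated)
Conditions: PivCl, Et3N, THF, −20 °C; then (S)-4-benzyloxazolidin-2-one, LiCl, rt; separation of diastereomers on silica
Reagents that add atoms: (S)-4-benzyloxazolidin-2-one O=C1N[C@@H](Cc2ccccc2)CO1
Why: N-acylation of a chiral oxazolidinone through the mixed anhydride turns the racemate into two diastereomeric imides that should separate by chromatography (resolution by a covalent auxiliary); the configuration of 24 is to be confirmed by X-ray crystallography.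

Step 18
Reactants: 24 (4S)-4-benzyl-3-[(1R,2S,4aR,8aR)-2-methyl-1,2,4a,5,6,7,8,8a-octahydronaphthalene-1-carbonyl]-1,3-oxazolidin-2-one
Product: 25 [(1R,2S,4aR,8aR)-2-methyl-1,2,4a,5,6,7,8,8a-octahydronaphthalen-1-yl]methanol
Conditions: LiBH4, MeOH (1 equiv), Et2O, 0 °C
Reagents that add atoms: none
Why: reductive cleavage of the N-acyloxazolidinone to the primary alcohol with recovery of the auxiliary and no change at any stereocentre.

Step 19
Reactants: 25 [(1R,2S,4aR,8aR)-2-methyl-1,2,4a,5,6,7,8,8a-octahydronaphthalen-1-yl]methanol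
Product: 26 (1R,2S,4aR,8aR)-2-methyl-1,2,4a,5,6,7,8,8a-octahydronaphthalene-1-carbaldehyde
Conditions: Dess–Martin periodinane, CH2Cl2, rt
Reagents that add atoms: none
Why: Dess–Martin oxidation to the aldehyde; C1 already has the thermodynamically preferred configuration, so enolisation cannot erode it.

Step 20
Reactants: 13 3-bromo-4-hydroxy-5-iodo-1-[2-(trimethylsilyl)ethoxy]pyridin-2(1H)-one; 6 (1R,5R,6R)-5-hydroxy-7-oxabicyclo[4.1.0]heptan-2-one
Product: 28 mixed di-tert-butylsilyl ketal linking O4 of pyridone 13 to the hydroxyl oxygen of epoxy ketone 6, via aryl silyl triflate 27 (not isolated)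
Conditions: tBu2Si(OTf)2 (1.0 equiv), 2,6-lutidine, CH2Cl2, −40 to 0 °C; then 6, DMAP (cat.), rt
Reagents that add atoms: di-tert-butylsilyl bis(trifluoromethanesulfonate) CC(C)(C)[Si](OS(=O)(=O)C(F)(F)F)(OS(=O)(=O)C(F)(F)F)C(C)(C)C
Why: stepwise substitution at a silylene bis(triflate), in which the acidic 4-OH displaces the first triflate and the secondary alcohol of 6 the second, giving the unsymmetrical silyl ketal (temporary silicon tether) that the tert-butyl groups protect from hydrolysis.

Step 21
Reactants: 28 mixed di-tert-butylsilyl ketal of 13 and 6; 26 (1R,2S,4aR,8aR)-2-methyl-1,2,4a,5,6,7,8,8a-octahydronaphthalene-1-carbaldehyde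
Product: 31 silylene-bridged three-component adduct (C5–C1′ bond formed; C1′–OH trans to the oxirane; secondary carbinol at C3 as epimer mixture), via cyclised lithium alkoxide 29 (not isolated), via C3-lithiated alkoxide 30 (not isolated)
Conditions: t-BuLi (1.05 equiv), THF (0.01 M), −100 °C; t-BuLi (3.1 equiv), −78 °C; 26 (1.5 equiv), −78 °C; sat. NH4Cl
Reagents that add atoms: none
Why: Proposed new method: iodine–lithium exchange at C5 (expected to outrun both C–Br exchange and alkyllithium addition to the ketone at −100 °C) gives an aryllithium that the O–Si–O tether holds over the ketone, to which it adds intramolecularly; the closest known reaction types are the Parham cyclisation (halogen–lithium exchange followed by intramolecular addition to a ketone) and temporary silicon-tethered cyclisations. The ring that closes is a temporary nine-membered silyl ketal ring (C5, C4, O, Si, O, C4′ and the cyclohexane carbons back to C1′), formed in the 9-exo-trig mode and turning the cyclohexanone into a bridged bicyclo[5.2.2] system. The new quaternary carbinol centre C1′ is controlled by the C4′ stereocentre through the tether: the five-atom bridge can only reach the carbonyl face syn to C4′–O and the oxirane oxygen, so the pyridone ends cis to the oxirane and the C1′–OH trans, as in the target, and the same geometry keeps the carbanion away from the backside of the oxirane C–O bonds. A second exchange at C3–Br then gives the 3-lithio pyridone, which adds to aldehyde 26 (ordinary 1,2-addition), so three components are joined around the pyridone core in one flask; the carbinol centre formed here is not controlled and is removed by oxidation in step 22. The step needs C–I exchange before C–Br exchange (secured by the two different halogens), cyclisation faster than 1,3 O-to-C silyl migration (secured by the tert-butyl groups on silicon) and high dilution against intermolecular addition.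

Step 22
Reactants: 31 silylene-bridged three-component adduct
Product: 32 silylene-bridged 3-acyl pyridone (ketone)
Conditions: Dess–Martin periodinane, CH2Cl2, rt
Reagents that add atoms: none
Why: Dess–Martin oxidation of the secondary pyridyl carbinol, in which both epimers converge on one ketone and the tertiary alcohol cannot react.

Step 23
Reactants: 32 silylene-bridged 3-acyl pyridone
Product: 33 fischerin
Conditions: TBAF, AcOH (1:1), THF, 0 °C to rt
Reagents that add atoms: none
Why: fluoride-mediated global desilylation, in which cleavage of the silylene frees the 4-OH and the C4′–OH and β-elimination of the 2-(trimethylsilyl)ethyl group frees the N–OH, with acetic acid buffering against Payne rearrangement of the trans-hydroxy epoxide.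

**Compound list**
1 | cyclohexa-1,3-diene | C1=CC=CCC1 | starting material
2 | cis-cyclohex-2-ene-1,4-diyl diacetate (meso) | CC(=O)O[C@H]1CC[C@@H](OC(C)=O)C=C1 | intermediate
3 | (1R,4S)-4-hydroxycyclohex-2-en-1-yl acetate | O[C@H]1CC[C@@H](OC(C)=O)C=C1 | intermediate
4 | (1R,2R,5S,6S)-5-hydroxy-7-oxabicyclo[4.1.0]heptan-2-yl acetate (all-cis) | O[C@H]1CC[C@@H](OC(C)=O)[C@H]2O[C@@H]12 | intermediate
5 | (1R,2R,6R)-5-oxo-7-oxabicyclo[4.1.0]heptan-2-yl acetate | O=C1CC[C@@H](OC(C)=O)[C@H]2O[C@@H]12 | intermediate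
6 | (1R,5R,6R)-5-hydroxy-7-oxabicyclo[4.1.0]heptan-2-one | O=C1CC[C@@H](O)[C@H]2O[C@@H]12 | intermediate
7 | 2-chloro-4-nitropyridine 1-oxide | [O-][n+]1ccc(cc1Cl)[N+](=O)[O-] | starting material
8 | 4-(benzyloxy)-2-chloropyridine 1-oxide | [O-][n+]1ccc(OCc2ccccc2)cc1Cl | intermediate
9 | 4-(benzyloxy)-1-hydroxypyridin-2(1H)-one | O=c1cc(OCc2ccccc2)ccn1O | intermediate
10 | 4-(benzyloxy)-1-[2-(trimethylsilyl)ethoxy]pyridin-2(1H)-one | O=c1cc(OCc2ccccc2)ccn1OCC[Si](C)(C)C | intermediate
11 | 4-hydroxy-1-[2-(trimethylsilyl)ethoxy]pyridin-2(1H)-one | O=c1cc(O)ccn1OCC[Si](C)(C)C | intermediate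
12 | 3-bromo-4-hydroxy-1-[2-(trimethylsilyl)ethoxy]pyridin-2(1H)-one | O=c1c(Br)c(O)ccn1OCC[Si](C)(C)C | intermediate
13 | 3-bromo-4-hydroxy-5-iodo-1-[2-(trimethylsilyl)ethoxy]pyridin-2(1H)-one | O=c1c(Br)c(O)c(I)cn1OCC[Si](C)(C)C | intermediate
14 | 2-(3-chloropropyl)-1,3-dioxolane | ClCCCC1OCCO1 | starting material
15 | (2E,4E)-hexa-2,4-dien-1-yl acetate | C/C=C/C=C/COC(C)=O | starting material
16 | [3-(1,3-dioxolan-2-yl)propyl]magnesium chloride | Cl[Mg]CCCC1OCCO1 | intermediate
17 | 2-[(5E,7E)-nona-5,7-dien-1-yl]-1,3-dioxolane | C/C=C/C=C/CCCCC1OCCO1 | intermediate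
18 | (6E,8E)-deca-6,8-dienal | C/C=C/C=C/CCCCC=O | intermediate
19 | methyl (2Z,8E,10E)-dodeca-2,8,10-trienoate | C/C=C/C=C/CCCC/C=C\C(=O)OC | intermediate
20 | rac-methyl (1S,2S,4aR,8aR)-2-methyl-1,2,4a,5,6,7,8,8a-octahydronaphthalene-1-carboxylate (all-cis; one enantiomer drawn) | C[C@H]1C=C[C@H]2CCCC[C@H]2[C@H]1C(=O)OC | intermediate
21 | rac-methyl (1R,2S,4aR,8aR)-2-methyl-1,2,4a,5,6,7,8,8a-octahydronaphthalene-1-carboxylate (one enantiomer drawn) | C[C@H]1C=C[C@H]2CCCC[C@H]2[C@@H]1C(=O)OC | intermediate
22 | rac-(1R,2S,4aR,8aR)-2-methyl-1,2,4a,5,6,7,8,8a-octahydronaphthalene-1-carboxylic acid (one enantiomer drawn) | C[C@H]1C=C[C@H]2CCCC[C@H]2[C@@H]1C(=O)O | intermediate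
23 | mixed pivalic anhydride of 22 (racemic; one enantiomer drawn) | C[C@H]1C=C[C@H]2CCCC[C@H]2[C@@H]1C(=O)OC(=O)C(C)(C)C | intermediate
24 | (4S)-4-benzyl-3-[(1R,2S,4aR,8aR)-2-methyl-1,2,4a,5,6,7,8,8a-octahydronaphthalene-1-carbonyl]-1,3-oxazolidin-2-one | C[C@H]1C=C[C@H]2CCCC[C@H]2[C@@H]1C(=O)N1[C@@H](Cc2ccccc2)COC1=O | intermediate
25 | [(1R,2S,4aR,8aR)-2-methyl-1,2,4a,5,6,7,8,8a-octahydronaphthalen-1-yl]methanol | C[C@H]1C=C[C@H]2CCCC[C@H]2[C@@H]1CO | intermediate
26 | (1R,2S,4aR,8aR)-2-methyl-1,2,4a,5,6,7,8,8a-octahydronaphthalene-1-carbaldehyde | C[C@H]1C=C[C@H]2CCCC[C@H]2[C@@H]1C=O | intermediate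
27 | 3-bromo-4-{[di-tert-butyl(trifluoromethanesulfonyloxy)silyl]oxy}-5-iodo-1-[2-(trimethylsilyl)ethoxy]pyridin-2(1H)-one | Brc1c(O[Si](OS(=O)(=O)C(F)(F)F)(C(C)(C)C)C(C)(C)C)c(I)cn(OCC[Si](C)(C)C)c1=O | intermediate
28 | mixed di-tert-butylsilyl ketal: silicon links O4 of the 3-bromo-5-iodo pyridone to the C5 oxygen of the epoxy ketone (oxirane cis to that oxygen) | Brc1c(O[Si](C(C)(C)C)(C(C)(C)C)O[C@@H]2CCC(=O)[C@@H]3O[C@H]23)c(I)cn(OCC[Si](C)(C)C)c1=O | intermediate
29 | cyclised lithium alkoxide: pyridone C5 bonded to C1′ (O–Li trans to the oxirane), silylene bridging O4 and O4′, C3–Br intact | Brc1c(O[Si]4(C(C)(C)C)C(C)(C)C)c([C@@]2(O[Li])CC[C@@H](O4)[C@H]3O[C@H]32)cn(OCC[Si](C)(C)C)c1=O | intermediate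
30 | C3-lithiated form of 29 | [Li]c1c(O[Si]4(C(C)(C)C)C(C)(C)C)c([C@@]2(O[Li])CC[C@@H](O4)[C@H]3O[C@H]32)cn(OCC[Si](C)(C)C)c1=O | intermediate
31 | silylene-bridged adduct with C3–CH(OH)–decalin (carbinol epimers), free C1′–OH, N–O–CH2CH2SiMe3 | C[C@H]1C=C[C@H]2CCCC[C@H]2[C@@H]1C(O)c1c(O[Si]4(C(C)(C)C)C(C)(C)C)c([C@@]2(O)CC[C@@H](O4)[C@H]3O[C@H]32)cn(OCC[Si](C)(C)C)c1=O | intermediate
32 | silylene-bridged 3-acyl pyridone (ketone of 31) | C[C@H]1C=C[C@H]2CCCC[C@H]2[C@@H]1C(=O)c1c(O[Si]4(C(C)(C)C)C(C)(C)C)c([C@@]2(O)CC[C@@H](O4)[C@H]3O[C@H]32)cn(OCC[Si](C)(C)C)c1=O | intermediate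
33 | fischerin: 5-[(1R,2S,5R,6R)-2,5-dihydroxy-7-oxabicyclo[4.1.0]heptan-2-yl]-1,4-dihydroxy-3-[(1R,2S,4aR,8aR)-2-methyl-1,2,4a,5,6,7,8,8a-octahydronaphthalene-1-carbonyl]pyridin-2(1H)-one | C[C@H]1C=C[C@H]2CCCC[C@H]2[C@@H]1C(=O)c1c(O)c([C@@]2(O)CC[C@@H](O)[C@H]3O[C@H]32)cn(O)c1=O | target

**Totals**
Total steps: 23. Longest linear sequence: 11 steps (steps 12–19, then 21–23, from 14/15 to 33).

**Steps most likely to fail**

Step 21 (Proposed new method). Possible failure processes: alkyllithium addition to or enolisation of the ketone before exchange, 1,3 O-to-C silyl migration in the ortho-lithiated silyl ether, or a nine-membered closure slow enough for intermolecular pathways to win. The fallback uses only known reaction types, sets out from 3, 13 and 26, and comes back to the route at 33.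
- From 3, silylation (TBSCl, imidazole) gives the silyl ether acetate F1, methanolysis (K2CO3, MeOH) gives the allylic alcohol F2, and Dess–Martin oxidation gives (S)-4-(tert-butyldimethylsilyloxy)cyclohex-2-enone F3.
- Mitsunobu reaction of 13 with 2-(trimethylsilyl)ethanol gives the bis(silylethyl) pyridone F4.
- Iodine–lithium exchange on F4 and 1,2-addition to F3 (expected anti to the γ-silyloxy group), then bromine–lithium exchange and addition to 26, give the diol F5.
- HF·pyridine removes the TBS group to give the triol F6, and Dess–Martin periodinane oxidises both secondary alcohols to the hydroxy enone ketone F7.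
- Trimethylsilylimidazole gives the tertiary silyl ether F8.
- Nucleophilic epoxidation (t-BuOOH, DBU), expected anti to the pseudo-axial OSiMe3 and so syn to the pyridone, gives the epoxy ketone F9.
- Luche reduction (NaBH4, CeCl3), expected anti to the oxirane, gives the cis-epoxy alcohol F10, and TBAF/AcOH then gives 33.

Step 20. Possible failure processes: incomplete second substitution at the hindered silicon, or hydrolytic loss of the aryl–O–Si bond on isolation. The fallback builds the alkyl–O–Si bond first with a monofunctional silane; it sets out from 6 and 13 and comes back at 28. Di-tert-butylchlorosilane and imidazole convert 6 into the hydrosilyl ether F11. NBS converts the Si–H bond into the bromosilane F12, which is used in situ with 13 and imidazole to give 28.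

Step 15. Possible failure processes: poor discrimination between cis- and trans-fused transition states, and thermal Z-to-E isomerisation of the dienophile. The fallback moves the origin of the C1 configuration from endo closure plus epimerisation to direct exo closure; it sets out from 18 and comes back at 21. E-selective Horner–Wadsworth–Emmons olefination (trimethyl phosphonoacetate, LiCl, DBU) gives methyl (2E,8E,10E)-dodeca-2,8,10-trienoate F13. Its thermal intramolecular Diels–Alder reaction through the exo transition state gives 21 directly, to be separated from the trans-fused endo adduct and saponified as in step 16.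

Further compounds
F1 | step 21 | (1R,4S)-4-[(tert-butyldimethylsilyl)oxy]cyclohex-2-en-1-yl acetate | CC(C)(C)[Si](C)(C)O[C@H]1CC[C@@H](OC(C)=O)C=C1
F2 | step 21 | (1R,4S)-4-[(tert-butyldimethylsilyl)oxy]cyclohex-2-en-1-ol | CC(C)(C)[Si](C)(C)O[C@H]1CC[C@@H](O)C=C1
F3 | step 21 | (S)-4-[(tert-butyldimethylsilyl)oxy]cyclohex-2-en-1-one | CC(C)(C)[Si](C)(C)O[C@H]1CCC(=O)C=C1
F4 | step 21 | 3-bromo-5-iodo-1,4-bis[2-(trimethylsilyl)ethoxy]pyridin-2(1H)-one | Brc1c(OCC[Si](C)(C)C)c(I)cn(OCC[Si](C)(C)C)c1=O
F5 | step 21 | diol from addition of the C5 lithium reagent to F3 (pyridone trans to OTBS) and of the C3 lithium reagent to 26 (carbinol epimers) | C[C@H]1C=C[C@H]2CCCC[C@H]2[C@@H]1C(O)c1c(OCC[Si](C)(C)C)c([C@@]2(O)CC[C@H](O[Si](C)(C)C(C)(C)C)C=C2)cn(OCC[Si](C)(C)C)c1=O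
F6 | step 21 | triol after removal of the TBS group | C[C@H]1C=C[C@H]2CCCC[C@H]2[C@@H]1C(O)c1c(OCC[Si](C)(C)C)c([C@@]2(O)CC[C@H](O)C=C2)cn(OCC[Si](C)(C)C)c1=O
F7 | step 21 | 4-aryl-4-hydroxycyclohex-2-enone bearing the decalinyl ketone | C[C@H]1C=C[C@H]2CCCC[C@H]2[C@@H]1C(=O)c1c(OCC[Si](C)(C)C)c([C@@]2(O)CCC(=O)C=C2)cn(OCC[Si](C)(C)C)c1=O
F8 | step 21 | trimethylsilyl ether of F7 | C[C@H]1C=C[C@H]2CCCC[C@H]2[C@@H]1C(=O)c1c(OCC[Si](C)(C)C)c([C@@]2(O[Si](C)(C)C)CCC(=O)C=C2)cn(OCC[Si](C)(C)C)c1=O
F9 | step 21 | epoxy ketone (oxirane cis to the pyridone, trans to OSiMe3) | C[C@H]1C=C[C@H]2CCCC[C@H]2[C@@H]1C(=O)c1c(OCC[Si](C)(C)C)c([C@@]2(O[Si](C)(C)C)CCC(=O)[C@H]3O[C@H]32)cn(OCC[Si](C)(C)C)c1=O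
F10 | step 21 | cis-epoxy alcohol (tris-silyl-protected fischerin) | C[C@H]1C=C[C@H]2CCCC[C@H]2[C@@H]1C(=O)c1c(OCC[Si](C)(C)C)c([C@@]2(O[Si](C)(C)C)CC[C@@H](O)[C@H]3O[C@H]32)cn(OCC[Si](C)(C)C)c1=O
F11 | step 20 | di-tert-butylsilyl (Si–H) ether of 6 | O=C1CC[C@@H](O[SiH](C(C)(C)C)C(C)(C)C)[C@H]2O[C@@H]12
F12 | step 20 | bromo(di-tert-butyl)silyl ether of 6 | O=C1CC[C@@H](O[Si](Br)(C(C)(C)C)C(C)(C)C)[C@H]2O[C@@H]12
F13 | step 15 | methyl (2E,8E,10E)-dodeca-2,8,10-trienoate | C/C=C/C=C/CCCC/C=C/C(=O)OC
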